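A substrate whose fall ignores the reagent cannot be meeting the reagent in that fall.

| setting | cedar | maple | green | grey | violet |
|---|---|---|---|---|---|
| substrate | 20 mM | 20 mM | 20 mM | 20 mM (fed, over 5.0 min) | 20 mM |
| reagent | 20 mM | 40 mM | 20.0 mM (fed, over 5.0 min) | 20.0 mM | 20.0 mM |
| remark | run made earlier | run made earlier | all else is in the flask from the start; the feed brings no volume worth counting | all else is in the flask from the start; the feed brings no volume worth counting | everything together at the start |
| time |  |  | 8.0 min | 8.0 min | 8.0 min |

cedar run (percent of the substrate charged)

| time / min | target / % | substrate / % |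
|---|---|---|
| 0.417 | 10.8 | 67.1 |
| 0.667 | 19.7 | 53.4 |
| 0.833 | 22.0 | 47.8 |
| 1.33 | 33.9 | 27.0 |
| 2.00 | 40.2 | 14.8 |
| 3.00 | 45.2 | 6.8 |
| 5.00 | 47.7 | 0 |

maple run (percent of the substrate charged)

| time / s | target / % | substrate / % |
|---|---|---|
| 10.0 | 6.1 | 86.2 |
| 12.0 | 9.2 | 83.9 |
| 20.0 | 14.1 | 73.4 |
| 25.0 | 16.0 | 67.3 |
| 40.0 | 26.4 | 52.0 |
| 60.0 | 36.3 | 39.7 |
| 90.0 | 45.4 | 23.9 |

(each reading ± 1 percentage point)



1. the flask that comes out highest in amount of target, in percent of the substrate charged, or "all alike" when all lie within 1.5 percentage points (green / grey / violet / all alike)
2. target at the end, in percent of the substrate charged, green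
3. target at the end, in percent of the substrate charged, grey
4. target at the end, in percent of the substrate charged, violet

From the cedar run I read a first-order constant of 0.955 /min and from the maple run 0.954 /min, although maple held twice the reagent. Yet the target per substrate lost, the selectivity, read 47.7% in cedar and 59.7% in maple, each at its last reading. These numbers go together once a fork stands after the fall, so I followed one molecule past it.

I gave it the chance c·R/(R+K), with R the mean reagent as a fraction of the substrate charge, taken as the charge less half the target. That gave 0.761 for cedar and 1.77 for maple. The two runs then gave a ceiling c of 0.735 and K, the reagent level at which the chance is half its ceiling, of 0.412, both readings with their scatter.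

In green I reckoned that a substrate molecule lives 1.05 min, shorter than the feed, so I took it to meet reagent worth about 0.209 of the charge, a chance of 24.8%. Violet has cedar's charges, so I took 47.7% for it. For grey I assumed cedar's mean reagent and reckoned 1.19% of its substrate still unused at the end, which gave me 47.1%. I chose violet, by less than the scatter.

The forecast differed from my reckoning: grey highest, with green 18%, grey 56%, violet 48%, saying of grey that "slow substrate feed keeps the flux low with reagent present".

The flasks gave green 28.3%, grey 42.1% and violet 49.2%, so violet stood highest.

    substrate → intermediate (k = 0.0120 /s)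
    reagent ⇌ dormant form (K = 1.70, k = 0.00830 /s)
    reagent + intermediate → target (k = 4.20 /M/s)
    substrate → side product (k = 0.00380 /s)
    intermediate → side product (k = 0.0180 /s)

In grey at 4.00 min, the dormant form held 50.2% of the reagent charged, with 24.9% free. For the neighbour of violet charged with 5.0 mM of reagent, its target puts R at 0.162, so c and K give a chance of 20.7%, and that flask held 17.6% of target.

All runs are simulated on assumed constants; scatter was added.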